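A direct plan would take rings A and B from the shelf and close ring C last: 1-(2,6-dihydroxy-4-methoxyphenyl)ethanone A1 would be C-prenylated twice in aqueous alkali to the 3,5-diprenyl ketone A2.
After silylation of both phenols and a detrifluoroacetylative diazo transfer, the silyl groups would be exchanged for two esters of 3-acetoxy-4-methoxybenzoyl chloride A3 to give the bis-aroyl diazoketone A4.
Rh2(OAc)4 (a divalent-rhodium carboxylate dimer) would then have to turn A4, by way of a seven-membered carbonyl ylide and a flavone epoxide, into the 5-O-aroyl flavonol A5, and methanolysis would free the target.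
The first weak point would be the double C-prenylation of the phenoxide: O-alkylation, mono-alkylation and over-alkylation would compete in the one step through which all material must pass.
The second would be the carbenoid ring closure: an untested cascade on the most advanced intermediate, with the closure left to chance between the ester carbonyl oxygen (ring C), the ester ether oxygen (oxonium ylide, coumaranone), Wolff rearrangement and the two electron-rich prenyl alkenes.
The third would be the stretch of silylation, diazo transfer, desilylation and double aroylation: four operations would add only an N2 unit and two acyl groups, one of which would be discarded at the end.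

Plan of the new route
The retrosynthesis cuts O1–C2 (cyclodehydration) and C4a–C5 (Claisen closure) in one operation, then C2–C3 (dianion aroylation), C4–C4a (acylation of a pyranone methyl group) and the two prenyl C–C bonds (enolate alkylation of methyl acetoacetate).
The enabling feature is ring A: a fully substituted phloroglucinol in which the O-bearing carbons C5, C7 and C8a alternate with the C-bearing carbons C4a, C6 and C8, symmetric about the C4a–C7 axis. C5–C6–C7–C8–C8a is therefore a 2,4-diprenyl-3,5-dioxo acid that can be stored as a 4-methoxy-3,5-diprenyl-2-pyranone (4-OMe = 7-OMe, ring oxygen = O1, lactone C=O = 5-OH).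
The rings arise in the order 2-pyranone, then ring A from it by lactone opening and Claisen closure, then ring C by dehydration; ring B is carried in from methyl isovanillate.
The weak steps do not occur: no phenol is prenylated (both prenyl groups go onto a β-keto ester before any ring exists), no diazo or carbenoid chemistry is used, the only protecting groups are two MOM ethers that fall off in the ring-closing step, and ring C has no regiochemical choice because the two phenols it can use are equivalent.
Key step: step 9

Remark on the chemistry: the target has no stereocentre; the stereocentres of the open-chain intermediates are enolisable, are carried as mixtures and vanish on ring formation.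

Step 1
Reactants: 1 methyl acetoacetate (methyl 3-oxobutanoate); 2 1-bromo-3-methylbut-2-ene (prenyl bromide, 2.3 equiv in two portions)
Product: 3 methyl 7-methyl-2-(3-methylbut-2-en-1-yl)-3-oxooct-6-enoate (racemic)
Conditions: NaH (1.1 equiv), THF, 0 °C; n-BuLi (1.05 equiv), 0 °C; 2 (1.0 equiv), 0 °C; then 2 (1.3 equiv), rt to 40 °C; aq. NH4Cl
Reagents that add atoms: none
Why: Dianion alkylation of a β-keto ester: the γ-carbanion of the sodium lithium dianion, the more basic site, should take the first prenyl group and the remaining α-enolate the second from the same allylic bromide in the same flask, so that both prenyl C–C bonds are made by enolate C-alkylation before any ring exists; the new stereocentre at C2 is racemic and is lost in step 2.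

Step 2
Reactants: 3 methyl 7-methyl-2-(3-methylbut-2-en-1-yl)-3-oxooct-6-enoate; 4 N-methoxy-N-methylacetamide
Product: 6 4-hydroxy-6-methyl-3,5-bis(3-methylbut-2-en-1-yl)-2H-pyran-2-one, via diketo ester 5 (not isolated)
Conditions: LiN(iPr)2 (2.2 equiv), THF, −78 to −20 °C; 4 (1.2 equiv), −78 to 0 °C; dilute HCl work-up; crude 5, DBU (1.5 equiv), toluene, 80 °C; dilute HCl
Reagents that add atoms: none
Why: Acylation of the β-keto ester dianion at its γ-carbon by the Weinreb amide, whose chelated adduct prevents over-addition, should give the 3,5-diketo ester 5 as a mixture of diastereomers and enols, and DBU-promoted enol lactonisation with loss of methanol then closes the 4-hydroxy-2-pyranone, in which both former stereocentres are sp2 carbons.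

Step 3
Reactants: 6 4-hydroxy-6-methyl-3,5-bis(3-methylbut-2-en-1-yl)-2H-pyran-2-one
Product: 7 4-methoxy-6-methyl-3,5-bis(3-methylbut-2-en-1-yl)-2H-pyran-2-one
Conditions: Me2SO4 (1.5 equiv), K2CO3 (2 equiv), acetone, reflux
Reagents that add atoms: dimethyl sulfate, COS(=O)(=O)OC
Why: O-Alkylation of the acidic 4-hydroxy-2-pyranone (a vinylogous carboxylic acid) as its potassium salt with dimethyl sulfate should fix the future 7-OMe as the 4-methoxy-2-pyranone, the isomeric 2-methoxy-4-pyranone being the expected minor product and separable by chromatography.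

Step 4
Reactants: 8 methyl glycolate (methyl 2-hydroxyacetate)
Product: 9 methyl 2-(methoxymethoxy)acetate
Conditions: MeOCH2Cl (1.3 equiv), iPr2NEt (1.6 equiv), CH2Cl2, 0 °C to rt
Reagents that add atoms: chloromethyl methyl ether, COCCl
Why: Alkylation of the alcohol with chloromethyl methyl ether under amine base (MOM acetal formation) should give a mask for the future 3-OH that is inert to amide bases and methoxide and is cleaved by dilute acid.

Step 5
Reactants: 9 methyl 2-(methoxymethoxy)acetate
Product: 10 N-methoxy-2-(methoxymethoxy)-N-methylacetamide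
Conditions: MeNH(OMe)·HCl (1.5 equiv), iPrMgCl (3.0 equiv), THF, −20 to 0 °C
Reagents that add atoms: N,O-dimethylhydroxylamine hydrochloride, CNOC.Cl
Why: Weinreb amide formation by aminolysis of the methyl ester with the chloromagnesium amide of N,O-dimethylhydroxylamine should stop cleanly at the amide because its magnesium chelate does not react further.

Step 6
Reactants: 7 4-methoxy-6-methyl-3,5-bis(3-methylbut-2-en-1-yl)-2H-pyran-2-one; 10 N-methoxy-2-(methoxymethoxy)-N-methylacetamide
Product: 11 4-methoxy-6-[3-(methoxymethoxy)-2-oxopropyl]-3,5-bis(3-methylbut-2-en-1-yl)-2H-pyran-2-one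
Conditions: LiN(iPr)2 (1.1 equiv), THF, −78 °C; 10 (1.2 equiv), −78 to 0 °C; aq. NH4Cl
Reagents that add atoms: none
Why: Vinylogous deprotonation of the 6-methyl group, the only C–H whose anion is conjugated with the lactone carbonyl now that C3 and C5 are substituted, should give a lithium trienolate that is acylated by the Weinreb amide (Weinreb ketone synthesis), and because the chelated tetrahedral adduct releases the acidic ketone only on quench one equivalent of base suffices.

Step 7
Reactants: 12 methyl 3-hydroxy-4-methoxybenzoate (methyl isovanillate)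
Product: 13 methyl 4-methoxy-3-(methoxymethoxy)benzoate
Conditions: MeOCH2Cl (1.5 equiv), iPr2NEt (2 equiv), CH2Cl2, 0 °C to rt
Reagents that add atoms: chloromethyl methyl ether, COCCl
Why: MOM protection of the phenol by alkylation with chloromethyl methyl ether should make ring B inert to the amide base of step 8 and to methoxide, and the acetal is cleaved in the acid stage of step 9.

Step 8
Reactants: 11 4-methoxy-6-[3-(methoxymethoxy)-2-oxopropyl]-3,5-bis(3-methylbut-2-en-1-yl)-2H-pyran-2-one; 13 methyl 4-methoxy-3-(methoxymethoxy)benzoate (1.2 equiv)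
Product: 14 1-[4-methoxy-3-(methoxymethoxy)phenyl]-2-(methoxymethoxy)-4-[4-methoxy-3,5-bis(3-methylbut-2-en-1-yl)-2-oxo-2H-pyran-6-yl]butane-1,3-dione (racemic, enolisable)
Conditions: LiN(iPr)2 (3.2 equiv), THF, −78 to −30 °C; 13, −78 to 0 °C; aq. NH4Cl
Reagents that add atoms: none
Why: Claisen acylation of a dianion: the first equivalent of base should remove a proton from the methylene between pyranone and ketone, the second from the α-alkoxy methylene, and the dianion should attack the non-enolisable aryl ester at this last-formed and more basic carbon (the future C3) to make the C2–C3 bond, the third equivalent taking up the more acidic 1,3-diketone as it forms; the new stereocentre is racemic, enolisable and destroyed in step 9.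

Step 9
Reactants: 14 1-[4-methoxy-3-(methoxymethoxy)phenyl]-2-(methoxymethoxy)-4-[4-methoxy-3,5-bis(3-methylbut-2-en-1-yl)-2-oxo-2H-pyran-6-yl]butane-1,3-dione
Product: 18 3,5-dihydroxy-2-(3-hydroxy-4-methoxyphenyl)-7-methoxy-6,8-bis(3-methylbut-2-en-1-yl)-4H-chromen-4-one, via triketo ester 15 (not isolated), via acylphloroglucinol diketone 16 (not isolated), via bis-MOM flavonol 17 (not isolated)
Conditions: Mg(OMe)2 (8 equiv), MeOH, reflux, Ar; then 0 °C, aq. HCl to ca. 1.5 M, MeOH–THF, 45 °C
Reagents that add atoms: magnesium methoxide, C[O-].C[O-].[Mg+2] (the ester methoxy group of 15 only)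
Why: Magnesium-bound methoxide should open the enol lactone at its carbonyl carbon to the chelated triketo ester 15, in which the lactone geometry keeps the ester carbon and C8 cis on the C6=C7 enol-ether bond; the carbanion at C4a, flanked by the C8a and C4 carbonyl groups, then attacks the ester carbon (the future C5) in a Claisen (Dieckmann-type) acyl substitution, methoxide leaves, and tautomerisation gives the aromatic ring A of 16, so that one aromatic ring (the 2-pyranone) is converted into another (the benzene ring). The closest known reactions are the Claisen-mode cyclisation of 3,5,7-triketo esters and of 6-(2-oxoalkyl)-4-methoxy-2-pyranones to acylphloroglucinols under magnesium or alkali methoxide, and the acid cyclodehydration of 2-hydroxyaryl 1,3-diketones (Baker–Venkataraman diketones) to flavones. Ring A closes by anionic 6-exo-trig C–C bond formation (C4a–C5) followed by enolisation, and ring C closes in the acid stage by attack of a phenol oxygen on the aryl ketone carbon C2 (6-exo-trig hemiketal formation) and loss of water to 17, while the same acid transfers both MOM groups to methanol. No stereocentre is formed, and the enolisable stereocentres of 14 and 15 end as sp2 carbons. The step needs the Claisen mode to win over aldol-type closures and over retro-Claisen loss of the aroyl group: the carbons that could close other six-membered rings (C6, C8, C3) are all fully substituted, so such adducts cannot aromatise and revert, whereas the 1,3-diketone is protected as its magnesium enolate and aromatisation makes the Claisen closure irreversible. Ring C has no regiochemical choice because the 7-oxygen is already a methyl ether and the two free phenol oxygens of 16 are equivalent by the symmetry of ring A about the C4a–C7 axis, and the prenyl alkenes meet only methoxide and dilute acid.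

Compound list
1 | methyl acetoacetate (methyl 3-oxobutanoate) | COC(=O)CC(C)=O | starting material
2 | 1-bromo-3-methylbut-2-ene (prenyl bromide) | CC(C)=CCBr | starting material
3 | methyl 7-methyl-2-(3-methylbut-2-en-1-yl)-3-oxooct-6-enoate (racemic) | COC(=O)C(CC=C(C)C)C(=O)CCC=C(C)C | intermediate
4 | N-methoxy-N-methylacetamide | CC(=O)N(C)OC | starting material
5 | methyl 4-acetyl-7-methyl-2-(3-methylbut-2-en-1-yl)-3-oxooct-6-enoate (mixture of diastereomers and enols) | COC(=O)C(CC=C(C)C)C(=O)C(CC=C(C)C)C(C)=O | intermediate (not isolated)
6 | 4-hydroxy-6-methyl-3,5-bis(3-methylbut-2-en-1-yl)-2H-pyran-2-one | Cc1oc(=O)c(CC=C(C)C)c(O)c1CC=C(C)C | intermediate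
7 | 4-methoxy-6-methyl-3,5-bis(3-methylbut-2-en-1-yl)-2H-pyran-2-one | COc1c(CC=C(C)C)c(C)oc(=O)c1CC=C(C)C | intermediate
8 | methyl glycolate (methyl 2-hydroxyacetate) | COC(=O)CO | starting material
9 | methyl 2-(methoxymethoxy)acetate | COCOCC(=O)OC | intermediate
10 | N-methoxy-2-(methoxymethoxy)-N-methylacetamide | COCOCC(=O)N(C)OC | intermediate
11 | 4-methoxy-6-[3-(methoxymethoxy)-2-oxopropyl]-3,5-bis(3-methylbut-2-en-1-yl)-2H-pyran-2-one | COCOCC(=O)Cc1oc(=O)c(CC=C(C)C)c(OC)c1CC=C(C)C | intermediate
12 | methyl 3-hydroxy-4-methoxybenzoate (methyl isovanillate) | COC(=O)c1ccc(OC)c(O)c1 | starting material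
13 | methyl 4-methoxy-3-(methoxymethoxy)benzoate | COCOc1cc(C(=O)OC)ccc1OC | intermediate
14 | 1-[4-methoxy-3-(methoxymethoxy)phenyl]-2-(methoxymethoxy)-4-[4-methoxy-3,5-bis(3-methylbut-2-en-1-yl)-2-oxo-2H-pyran-6-yl]butane-1,3-dione (racemic, enolisable) | COCOc1cc(C(=O)C(OCOC)C(=O)Cc2oc(=O)c(CC=C(C)C)c(OC)c2CC=C(C)C)ccc1OC | intermediate
15 | methyl (2E)-3-methoxy-8-(methoxymethoxy)-9-[4-methoxy-3-(methoxymethoxy)phenyl]-2,4-bis(3-methylbut-2-en-1-yl)-5,7,9-trioxonon-2-enoate (magnesium chelate; epimers at C4 and C8, drawn as the keto form) | COC(=O)/C(CC=C(C)C)=C(OC)\C(CC=C(C)C)C(=O)CC(=O)C(OCOC)C(=O)c1ccc(OC)c(OCOC)c1 | intermediate (not isolated)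
16 | 1-[2,6-dihydroxy-4-methoxy-3,5-bis(3-methylbut-2-en-1-yl)phenyl]-3-[4-methoxy-3-(methoxymethoxy)phenyl]-2-(methoxymethoxy)propane-1,3-dione (racemic, enolisable) | COCOc1cc(C(=O)C(OCOC)C(=O)c2c(O)c(CC=C(C)C)c(OC)c(CC=C(C)C)c2O)ccc1OC | intermediate (not isolated)
17 | 5-hydroxy-7-methoxy-3-(methoxymethoxy)-2-[4-methoxy-3-(methoxymethoxy)phenyl]-6,8-bis(3-methylbut-2-en-1-yl)-4H-chromen-4-one | COCOc1cc(-c2oc3c(CC=C(C)C)c(OC)c(CC=C(C)C)c(O)c3c(=O)c2OCOC)ccc1OC | intermediate (not isolated)
18 | 3,5-dihydroxy-2-(3-hydroxy-4-methoxyphenyl)-7-methoxy-6,8-bis(3-methylbut-2-en-1-yl)-4H-chromen-4-one | COc1ccc(-c2oc3c(CC=C(C)C)c(OC)c(CC=C(C)C)c(O)c3c(=O)c2O)cc1O | target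

Total step count: 9. Longest linear sequence: 6 steps (steps 1, 2, 3, 6, 8 and 9).

Steps most likely to fail

Step 9. Methoxide may cleave the α-alkoxy 1,3-diketone (retro-Claisen loss of the aroyl group) faster than ring A closes, or the closure may stall at the ring-opened magnesium chelate because the doubly enolised chain is a poor nucleophile. The fallback sets out from 11 and comes back at 16. The same lactone opening and Claisen closure would be run on 11 itself (Mg(OMe)2, MeOH, reflux), which has a single ketone and no cleavable diketone, to give 1-[2,6-dihydroxy-4-methoxy-3,5-bis(3-methylbut-2-en-1-yl)phenyl]-2-(methoxymethoxy)ethanone F1. The C2–C3 bond would then be made on the finished ring A by crossed Claisen condensation of the trianion of F1 (LiN(SiMe3)2, 4.5 equiv, THF, −78 °C to rt) with ester 13, giving diketone 16, which is taken through the acid stage of step 9.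

Step 8. The second deprotonation may be incomplete, or proton transfer from the product to the dianion and attack of the excess amide base on the ester may stop the aroylation at low conversion. The fallback sets out from 11 and comes back at 14, making the C2–C3 bond at the aldehyde oxidation level. 3-Hydroxy-4-methoxybenzaldehyde F2 would be protected (MeOCH2Cl, iPr2NEt, CH2Cl2) as 4-methoxy-3-(methoxymethoxy)benzaldehyde F3. The dianion of 11 (LiN(iPr)2, 2.1 equiv, THF, −78 °C) would add to F3 in an aldol addition, which needs no third equivalent of base because the aldolate is not acidic, to give 6-[4-hydroxy-4-[4-methoxy-3-(methoxymethoxy)phenyl]-3-(methoxymethoxy)-2-oxobutyl]-4-methoxy-3,5-bis(3-methylbut-2-en-1-yl)-2H-pyran-2-one F4 as a mixture of diastereomers. Dess–Martin oxidation (NaHCO3, CH2Cl2) of F4 would then give 14.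

Step 2. Proton transfer from the enolisable amide to the hindered dianion, or retro-Claisen fragmentation of the diketo ester during lactonisation, may return 3. The fallback sets out from 2 and comes back at 6, building the pyranone from a ketone enol ether and a malonyl dichloride.
- Dimethyl malonate F5 would be alkylated with 2 (NaH, THF) to dimethyl 2-(3-methylbut-2-en-1-yl)malonate F6.
- F6 would be saponified (KOH, aq. MeOH; then dilute HCl) to 2-(3-methylbut-2-en-1-yl)malonic acid F7 and converted (oxalyl chloride, cat. DMF, CH2Cl2) into 2-(3-methylbut-2-en-1-yl)malonyl dichloride F8.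
- 6-Methylhept-5-en-2-one F9 would give its more substituted silyl enol ether, (Z)-trimethyl[(6-methylhepta-2,5-dien-2-yl)oxy]silane F10 (Me3SiCl, NaI, Et3N, MeCN).
- C-Acylation of F10 by F8 and O-acylation of the resulting enol (Et2O, −78 °C to rt) would close pyranone 6 directly.

Further compounds
F1 | step 9 | 1-[2,6-dihydroxy-4-methoxy-3,5-bis(3-methylbut-2-en-1-yl)phenyl]-2-(methoxymethoxy)ethanone | COCOCC(=O)c1c(O)c(CC=C(C)C)c(OC)c(CC=C(C)C)c1O
F2 | step 8 | 3-hydroxy-4-methoxybenzaldehyde (isovanillin) | COc1ccc(C=O)cc1O
F3 | step 8 | 4-methoxy-3-(methoxymethoxy)benzaldehyde | COCOc1cc(C=O)ccc1OC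
F4 | step 8 | 6-[4-hydroxy-4-[4-methoxy-3-(methoxymethoxy)phenyl]-3-(methoxymethoxy)-2-oxobutyl]-4-methoxy-3,5-bis(3-methylbut-2-en-1-yl)-2H-pyran-2-one (mixture of diastereomers) | COCOc1cc(C(O)C(OCOC)C(=O)Cc2oc(=O)c(CC=C(C)C)c(OC)c2CC=C(C)C)ccc1OC
F5 | step 2 | dimethyl malonate | COC(=O)CC(=O)OC
F6 | step 2 | dimethyl 2-(3-methylbut-2-en-1-yl)malonate | COC(=O)C(CC=C(C)C)C(=O)OC
F7 | step 2 | 2-(3-methylbut-2-en-1-yl)malonic acid | OC(=O)C(CC=C(C)C)C(=O)O
F8 | step 2 | 2-(3-methylbut-2-en-1-yl)malonyl dichloride | O=C(Cl)C(CC=C(C)C)C(=O)Cl
F9 | step 2 | 6-methylhept-5-en-2-one | CC(=O)CCC=C(C)C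
F10 | step 2 | (Z)-trimethyl[(6-methylhepta-2,5-dien-2-yl)oxy]silane | C/C(O[Si](C)(C)C)=C/CC=C(C)C
A1 | direct plan | 1-(2,6-dihydroxy-4-methoxyphenyl)ethanone | CC(=O)c1c(O)cc(OC)cc1O
A2 | direct plan | 1-[2,6-dihydroxy-4-methoxy-3,5-bis(3-methylbut-2-en-1-yl)phenyl]ethanone | CC(=O)c1c(O)c(CC=C(C)C)c(OC)c(CC=C(C)C)c1O
A3 | direct plan | 3-acetoxy-4-methoxybenzoyl chloride | COc1ccc(C(=O)Cl)cc1OC(C)=O
A4 | direct plan | 2-(diazoacetyl)-5-methoxy-4,6-bis(3-methylbut-2-en-1-yl)-1,3-phenylene bis(3-acetoxy-4-methoxybenzoate) | [N-]=[N+]=CC(=O)c1c(OC(=O)c2ccc(OC)c(OC(C)=O)c2)c(CC=C(C)C)c(OC)c(CC=C(C)C)c1OC(=O)c1ccc(OC)c(OC(C)=O)c1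
A5 | direct plan | 2-(3-acetoxy-4-methoxyphenyl)-3-hydroxy-7-methoxy-6,8-bis(3-methylbut-2-en-1-yl)-4-oxo-4H-chromen-5-yl 3-acetoxy-4-methoxybenzoate | COc1ccc(C(=O)Oc2c(CC=C(C)C)c(OC)c(CC=C(C)C)c3oc(-c4ccc(OC)c(OC(C)=O)c4)c(O)c(=O)c23)cc1OC(C)=O
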